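The ten-membered carbocycle is disconnected at C7–C8, the bond that joins the lactone β-carbon to the acyloxy carbon. The array O–C8–C7–C11(=C13H2)–C12 at the junction of carbocycle and α-methylene-γ-butyrolactone is the retron of a carbonyl allylation with allylic transposition. An intramolecular Nozaki–Hiyama–Kishi reaction of a 3-(bromomethyl)butenolide with a tethered β,γ-unsaturated aldehyde therefore closes the carbocycle onto the preformed lactone, sets C7 and C8, and unveils the exocyclic methylene in one operation. The open-chain precursor takes C6 from the D-glutamic acid chiral pool, C4 from a trans-selective lactone alkylation and the ring-cis C1=C10 alkene from an E-selective Wittig reaction. C8 is inverted during the final esterification.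

Key step: step 14

Remark: germacranolide numbering is used (carbocycle C1–C10, C1=C10 alkene, C14 on C10, C15 on C4, lactone O–C6/C7/C11(=C13)/C12, ester on O–C8); 1 and 8 are taken as catalogue compounds; the CIP descriptor of C7 switches between the free C8 alcohols (R) and the C8 esters (S) without any change in geometry.

Step 1
Reactants: 1 (5R)-5-(hydroxymethyl)oxolan-2-one
Product: 2 (2R)-5-oxooxolane-2-carbaldehyde
Conditions: Dess–Martin periodinane, CH2Cl2, 0 °C to rt; used crude
Reagents that add atoms: none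
Why: Dess–Martin oxidation converts the primary alcohol into the aldehyde under non-basic conditions, so the α-oxygenated stereocentre (future C6) should not epimerise.

Step 2
Reactants: 2 (2R)-5-oxooxolane-2-carbaldehyde
Product: 3 (5R)-5-ethenyloxolan-2-one
Conditions: Ph3PCH3Br, KHMDS, THF, −78 °C to 0 °C
Reagents that add atoms: methyltriphenylphosphonium bromide, C[P+](c1ccccc1)(c1ccccc1)c1ccccc1.[Br-]
Why: Wittig methylenation with the salt-free ylide at low temperature should be faster than enolisation of the α-acyloxy aldehyde or attack on the lactone, giving the vinyl lactone with C6 intact.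

Step 3
Reactants: 4 3-bromo-1,1-dimethoxypropane
Product: 5 3-iodo-1,1-dimethoxypropane
Conditions: NaI, acetone, reflux
Reagents that add atoms: sodium iodide, [Na+].[I-]
Why: Finkelstein halide exchange (SN2), driven by precipitation of sodium bromide from acetone, provides the more reactive iodide.

Step 4
Reactants: 3 (5R)-5-ethenyloxolan-2-one; 5 3-iodo-1,1-dimethoxypropane
Product: 7 3-[(3S,5R)-5-ethenyl-2-oxooxolan-3-yl]propanal, via dimethyl acetal 6 (not isolated)
Conditions: LDA, THF/DMPU, −78 °C; 5, −78 to −30 °C; then 1 M aq. HCl, THF, rt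
Reagents that add atoms: water, O
Why: Alkylation of the lactone lithium enolate should take place on the face anti to the C5 vinyl group (1,3-induction), which sets the trans (3S) centre that becomes C4, and the acidic work-up hydrolyses the dimethyl acetal to the aldehyde.

Step 5
Reactants: 8 1-[(3-bromopropoxy)methyl]-4-methoxybenzene
Product: 9 {3-[(4-methoxyphenyl)methoxy]propyl}triphenylphosphonium bromide
Conditions: PPh3, MeCN, reflux
Reagents that add atoms: triphenylphosphine, c1ccc(cc1)P(c1ccccc1)c1ccccc1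
Why: SN2 quaternisation of triphenylphosphine by the primary bromide gives the phosphonium salt.

Step 6
Reactants: 9 {3-[(4-methoxyphenyl)methoxy]propyl}triphenylphosphonium bromide; 10 methyl chloroformate
Product: 13 methyl 4-[(4-methoxyphenyl)methoxy]-2-(triphenyl-λ5-phosphanylidene)butanoate, via phosphorus ylide 11 (not isolated), via acylphosphonium chloride 12 (not isolated)
Conditions: NaHMDS (1 equiv), THF, −78 °C; ClCO2Me (1 equiv); NaHMDS (1 equiv), −78 to 0 °C
Reagents that add atoms: none
Why: C-Acylation of the non-stabilised ylide by the chloroformate followed by deprotonation of the resulting acylphosphonium salt (ylide acylation) should deliver the α-branched ester-stabilised ylide.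

Step 7
Reactants: 7 3-[(3S,5R)-5-ethenyl-2-oxooxolan-3-yl]propanal; 13 methyl 4-[(4-methoxyphenyl)methoxy]-2-(triphenyl-λ5-phosphanylidene)butanoate
Product: 14 methyl (2E)-5-[(3S,5R)-5-ethenyl-2-oxooxolan-3-yl]-2-{2-[(4-methoxyphenyl)methoxy]ethyl}pent-2-enoate
Conditions: toluene, 80 °C
Reagents that add atoms: none
Why: Wittig olefination with an α-substituted ester-stabilised ylide should give the E enoate, which places the C9 branch cis to the C2 chain and so fixes the ring-cis C1=C10 geometry of the target.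

Step 8
Reactants: 14 methyl (2E)-5-[(3S,5R)-5-ethenyl-2-oxooxolan-3-yl]-2-{2-[(4-methoxyphenyl)methoxy]ethyl}pent-2-enoate
Product: 15 (3R,5S,8E)-5,9-bis(hydroxymethyl)-11-[(4-methoxyphenyl)methoxy]undeca-1,8-dien-3-ol
Conditions: DIBAL-H (excess), CH2Cl2, −78 °C to 0 °C; Rochelle salt work-up
Reagents that add atoms: none
Why: DIBAL-H reduces the enoate by 1,2-addition to the allylic alcohol and the lactone to the diol in one operation, without touching a stereocentre or the PMB ether.

Step 9
Reactants: 15 (3R,5S,8E)-5,9-bis(hydroxymethyl)-11-[(4-methoxyphenyl)methoxy]undeca-1,8-dien-3-ol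
Product: 16 (3R,5S,8E)-5,9-bis({[tert-butyl(dimethyl)silyl]oxy}methyl)-11-[(4-methoxyphenyl)methoxy]undeca-1,8-dien-3-ol
Conditions: TBSCl (2.1 equiv), imidazole, CH2Cl2, −20 to 0 °C
Reagents that add atoms: tert-butyl(chloro)dimethylsilane, CC(C)(C)[Si](C)(C)Cl
Why: Silylation with TBSCl/imidazole is much faster at the two primary hydroxyls than at the secondary allylic one, which should leave only O–C6 free.

Step 10
Reactants: 16 (3R,5S,8E)-5,9-bis({[tert-butyl(dimethyl)silyl]oxy}methyl)-11-[(4-methoxyphenyl)methoxy]undeca-1,8-dien-3-ol; 17 2-(bromomethyl)prop-2-enoic acid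
Product: 18 (3R,5S,8E)-5,9-bis({[tert-butyl(dimethyl)silyl]oxy}methyl)-11-[(4-methoxyphenyl)methoxy]undeca-1,8-dien-3-yl 2-(bromomethyl)prop-2-enoate
Conditions: DCC, DMAP (cat.), CH2Cl2, 0 °C
Reagents that add atoms: none
Why: Steglich esterification acylates the secondary alcohol with retention at C6, and cold, DMAP-lean conditions should spare the allylic bromide.

Step 11
Reactants: 18 (3R,5S,8E)-5,9-bis({[tert-butyl(dimethyl)silyl]oxy}methyl)-11-[(4-methoxyphenyl)methoxy]undeca-1,8-dien-3-yl 2-(bromomethyl)prop-2-enoate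
Product: 19 (5R)-3-(bromomethyl)-5-[(2S,5E)-2,6-bis({[tert-butyl(dimethyl)silyl]oxy}methyl)-8-[(4-methoxyphenyl)methoxy]oct-5-en-1-yl]furan-2(5H)-one
Conditions: Grubbs second-generation catalyst (5 mol %), CH2Cl2 (5 mM), 40 °C
Reagents that add atoms: none
Why: Ring-closing metathesis between the vinyl group and the acrylate closes the five-membered butenolide with loss of ethene, which should be much faster than engagement of the trisubstituted alkene.

Step 12
Reactants: 19 (5R)-3-(bromomethyl)-5-[(2S,5E)-2,6-bis({[tert-butyl(dimethyl)silyl]oxy}methyl)-8-[(4-methoxyphenyl)methoxy]oct-5-en-1-yl]furan-2(5H)-one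
Product: 20 (5R)-3-(bromomethyl)-5-[(2S,5E)-2,6-bis({[tert-butyl(dimethyl)silyl]oxy}methyl)-8-hydroxyoct-5-en-1-yl]furan-2(5H)-one
Conditions: DDQ, CH2Cl2/pH 7 buffer, 0 °C
Reagents that add atoms: none
Why: Oxidative cleavage of the PMB ether by DDQ (benzylic hydride abstraction, then hydrolysis of the oxocarbenium ion) frees O–C8, while silyl ethers, allylic bromide and butenolide should remain untouched.

Step 13
Reactants: 20 (5R)-3-(bromomethyl)-5-[(2S,5E)-2,6-bis({[tert-butyl(dimethyl)silyl]oxy}methyl)-8-hydroxyoct-5-en-1-yl]furan-2(5H)-one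
Product: 21 (3E,7S)-8-[(2R)-4-(bromomethyl)-5-oxo-2,5-dihydrofuran-2-yl]-3,7-bis({[tert-butyl(dimethyl)silyl]oxy}methyl)oct-3-enal
Conditions: Dess–Martin periodinane, NaHCO3, CH2Cl2, 0 °C; used at once
Reagents that add atoms: none
Why: Buffered Dess–Martin oxidation should give the β,γ-unsaturated aldehyde without acid or base strong enough to move the alkene into conjugation.

Step 14
Reactants: 21 (3E,7S)-8-[(2R)-4-(bromomethyl)-5-oxo-2,5-dihydrofuran-2-yl]-3,7-bis({[tert-butyl(dimethyl)silyl]oxy}methyl)oct-3-enal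
Product: 23 (3aR,4S,6E,10S,11aR)-6,10-bis({[tert-butyl(dimethyl)silyl]oxy}methyl)-4-hydroxy-3-methylidene-3a,4,5,8,9,10,11,11a-octahydrocyclodeca[b]furan-2(3H)-one, via allylchromium(III) dichloride 22 (not isolated)
Conditions: CrCl2 (8 equiv), THF, rt; 21 added by syringe pump (final 2 mM); aq. NH4Cl
Reagents that add atoms: none
Why: Two equivalents of Cr(II) reduce the allylic C–Br bond to an η1-allylchromium(III) species (22, Cr on C13), which adds to the tethered aldehyde through its γ-carbon C7 in a six-membered chair transition state, so that the C7–C8 bond forms while the butenolide double bond moves to C11=C13 and appears as the exocyclic methylene. The closest known reaction type is the Nozaki–Hiyama–Kishi (Barbier-type) allylation of aldehydes with 3-(bromomethyl)furan-2(5H)-ones, together with NHK macrocyclisations that give medium-ring carbocycles fused to α-methylene lactones. The ten-membered carbocycle closes in a 10-exo-trig mode onto the carbonyl carbon, the lactone ring being already in place. C7 is controlled by C6: the aldehyde should add to the butenolide face anti to the C5 chain, giving the trans 6,7 ring fusion; C8 is controlled by the Zimmerman–Traxler chair, in which the ring-locked allylmetal (C6 trans to C13) and a pseudo-equatorial C9 place the C8–O bond anti to C6, which is the 8S alcohol, epimeric at C8 with the target ester and therefore what the invertive esterification of step 15 needs. The step needs cyclisation to beat oligomerisation and γ- over α-attack; slow addition at high dilution should secure the first and the SE2′ preference of allylchromium reagents the second, while the silyl ethers, the trisubstituted alkene and the lactone are inert to Cr(II).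

Step 15
Reactants: 23 (3aR,4S,6E,10S,11aR)-6,10-bis({[tert-butyl(dimethyl)silyl]oxy}methyl)-4-hydroxy-3-methylidene-3a,4,5,8,9,10,11,11a-octahydrocyclodeca[b]furan-2(3H)-one; 24 2-methylprop-2-enoic acid
Product: 25 (3aS,4R,6E,10S,11aR)-6,10-bis({[tert-butyl(dimethyl)silyl]oxy}methyl)-3-methylidene-2-oxo-2,3,3a,4,5,8,9,10,11,11a-decahydrocyclodeca[b]furan-4-yl 2-methylprop-2-enoate
Conditions: PPh3, DIAD, toluene, 0 °C to rt
Reagents that add atoms: none
Why: In this Mitsunobu esterification the methacrylate anion should displace the C8 oxyphosphonium group by SN2 with inversion, turning the 8S alcohol into the 8R ester of the target.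

Step 16
Reactants: 25 (3aS,4R,6E,10S,11aR)-6,10-bis({[tert-butyl(dimethyl)silyl]oxy}methyl)-3-methylidene-2-oxo-2,3,3a,4,5,8,9,10,11,11a-decahydrocyclodeca[b]furan-4-yl 2-methylprop-2-enoate
Product: 26 (3aS,4R,6E,10S,11aR)-6,10-bis(hydroxymethyl)-3-methylidene-2-oxo-2,3,3a,4,5,8,9,10,11,11a-decahydrocyclodeca[b]furan-4-yl 2-methylprop-2-enoate
Conditions: HF·pyridine, pyridine, THF, 0 °C to rt
Reagents that add atoms: none
Why: Fluoride-mediated cleavage of the two primary TBS ethers under buffered acidic conditions should leave the methacrylate, the α-methylene lactone and the trisubstituted alkene unchanged and avoid acyl migration.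

Compound list
1 | (5R)-5-(hydroxymethyl)oxolan-2-one | OC[C@H]1CCC(=O)O1 | starting material
2 | (2R)-5-oxooxolane-2-carbaldehyde | O=C[C@H]1CCC(=O)O1 | intermediate
3 | (5R)-5-ethenyloxolan-2-one | C=C[C@H]1CCC(=O)O1 | intermediate
4 | 3-bromo-1,1-dimethoxypropane | COC(OC)CCBr | starting material
5 | 3-iodo-1,1-dimethoxypropane | COC(OC)CCI | intermediate
6 | (3S,5R)-3-(3,3-dimethoxypropyl)-5-ethenyloxolan-2-one | COC(OC)CC[C@@H]1C(=O)O[C@@H](C=C)C1 | intermediate
7 | 3-[(3S,5R)-5-ethenyl-2-oxooxolan-3-yl]propanal | O=CCC[C@@H]1C(=O)O[C@@H](C=C)C1 | intermediate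
8 | 1-[(3-bromopropoxy)methyl]-4-methoxybenzene | COc1ccc(COCCCBr)cc1 | starting material
9 | {3-[(4-methoxyphenyl)methoxy]propyl}triphenylphosphonium bromide | COc1ccc(COCCC[P+](c2ccccc2)(c2ccccc2)c2ccccc2)cc1.[Br-] | intermediate
10 | methyl chloroformate | COC(=O)Cl | starting material
11 | {3-[(4-methoxyphenyl)methoxy]propylidene}triphenyl-λ5-phosphane | COc1ccc(COCCC=P(c2ccccc2)(c2ccccc2)c2ccccc2)cc1 | intermediate
12 | {1-methoxy-4-[(4-methoxyphenyl)methoxy]-1-oxobutan-2-yl}triphenylphosphonium chloride | COC(=O)C(CCOCc1ccc(OC)cc1)[P+](c1ccccc1)(c1ccccc1)c1ccccc1.[Cl-] | intermediate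
13 | methyl 4-[(4-methoxyphenyl)methoxy]-2-(triphenyl-λ5-phosphanylidene)butanoate | COC(=O)C(CCOCc1ccc(OC)cc1)=P(c1ccccc1)(c1ccccc1)c1ccccc1 | intermediate
14 | methyl (2E)-5-[(3S,5R)-5-ethenyl-2-oxooxolan-3-yl]-2-{2-[(4-methoxyphenyl)methoxy]ethyl}pent-2-enoate | COc1ccc(COCC/C(C(=O)OC)=C\CC[C@@H]2C(=O)O[C@@H](C=C)C2)cc1 | intermediate
15 | (3R,5S,8E)-5,9-bis(hydroxymethyl)-11-[(4-methoxyphenyl)methoxy]undeca-1,8-dien-3-ol | COc1ccc(COCC/C(CO)=C\CC[C@H](CO)C[C@@H](O)C=C)cc1 | intermediate
16 | (3R,5S,8E)-5,9-bis({[tert-butyl(dimethyl)silyl]oxy}methyl)-11-[(4-methoxyphenyl)methoxy]undeca-1,8-dien-3-ol | COc1ccc(COCC/C(CO[Si](C)(C)C(C)(C)C)=C\CC[C@H](CO[Si](C)(C)C(C)(C)C)C[C@@H](O)C=C)cc1 | intermediate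
17 | 2-(bromomethyl)prop-2-enoic acid | C=C(CBr)C(=O)O | starting material
18 | (3R,5S,8E)-5,9-bis({[tert-butyl(dimethyl)silyl]oxy}methyl)-11-[(4-methoxyphenyl)methoxy]undeca-1,8-dien-3-yl 2-(bromomethyl)prop-2-enoate | COc1ccc(COCC/C(CO[Si](C)(C)C(C)(C)C)=C\CC[C@H](CO[Si](C)(C)C(C)(C)C)C[C@@H](OC(=O)C(=C)CBr)C=C)cc1 | intermediate
19 | (5R)-3-(bromomethyl)-5-[(2S,5E)-2,6-bis({[tert-butyl(dimethyl)silyl]oxy}methyl)-8-[(4-methoxyphenyl)methoxy]oct-5-en-1-yl]furan-2(5H)-one | COc1ccc(COCC/C(CO[Si](C)(C)C(C)(C)C)=C\CC[C@H](CO[Si](C)(C)C(C)(C)C)C[C@H]2OC(=O)C(CBr)=C2)cc1 | intermediate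
20 | (5R)-3-(bromomethyl)-5-[(2S,5E)-2,6-bis({[tert-butyl(dimethyl)silyl]oxy}methyl)-8-hydroxyoct-5-en-1-yl]furan-2(5H)-one | OCC/C(CO[Si](C)(C)C(C)(C)C)=C\CC[C@H](CO[Si](C)(C)C(C)(C)C)C[C@H]1OC(=O)C(CBr)=C1 | intermediate
21 | (3E,7S)-8-[(2R)-4-(bromomethyl)-5-oxo-2,5-dihydrofuran-2-yl]-3,7-bis({[tert-butyl(dimethyl)silyl]oxy}methyl)oct-3-enal | O=CC/C(CO[Si](C)(C)C(C)(C)C)=C\CC[C@H](CO[Si](C)(C)C(C)(C)C)C[C@H]1OC(=O)C(CBr)=C1 | intermediate
22 | allylchromium(III) dichloride of 21 (Cr on the former CH2Br carbon C13) | O=CC/C(CO[Si](C)(C)C(C)(C)C)=C\CC[C@H](CO[Si](C)(C)C(C)(C)C)C[C@H]1OC(=O)C(C[Cr](Cl)Cl)=C1 | intermediate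
23 | (3aR,4S,6E,10S,11aR)-6,10-bis({[tert-butyl(dimethyl)silyl]oxy}methyl)-4-hydroxy-3-methylidene-3a,4,5,8,9,10,11,11a-octahydrocyclodeca[b]furan-2(3H)-one | O[C@H]1C/C(CO[Si](C)(C)C(C)(C)C)=C\CC[C@H](CO[Si](C)(C)C(C)(C)C)C[C@H]2OC(=O)C(=C)[C@H]12 | intermediate
24 | 2-methylprop-2-enoic acid (methacrylic acid) | C=C(C)C(=O)O | starting material
25 | (3aS,4R,6E,10S,11aR)-6,10-bis({[tert-butyl(dimethyl)silyl]oxy}methyl)-3-methylidene-2-oxo-2,3,3a,4,5,8,9,10,11,11a-decahydrocyclodeca[b]furan-4-yl 2-methylprop-2-enoate | C=C(C)C(=O)O[C@@H]1C/C(CO[Si](C)(C)C(C)(C)C)=C\CC[C@H](CO[Si](C)(C)C(C)(C)C)C[C@H]2OC(=O)C(=C)[C@H]12 | intermediate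
26 | (3aS,4R,6E,10S,11aR)-6,10-bis(hydroxymethyl)-3-methylidene-2-oxo-2,3,3a,4,5,8,9,10,11,11a-decahydrocyclodeca[b]furan-4-yl 2-methylprop-2-enoate | C=C(C)C(=O)O[C@@H]1C/C(CO)=C\CC[C@H](CO)C[C@H]2OC(=O)C(=C)[C@H]12 | target

Total step count: 16. Longest linear sequence: 13 steps (1, 2, 4, 7–16).

Steps most likely to fail

Step 14 (key step). Intermolecular allylation may outrun ring closure, and the β,γ-unsaturated aldehyde may isomerise into conjugation on the Lewis-acidic chromium salts before it is captured. The fallback replaces the in-situ Barbier-type organometallic by an isolable allylboron reagent. It sets out from 19, whose allylic bromide is borylated (B2pin2, Pd2(dba)3 cat., toluene, 50 °C) to the allylboronate PMB ether F1. DDQ then frees the primary alcohol F2, and buffered Dess–Martin oxidation gives the boronate aldehyde F3. Sc(OTf)3-catalysed intramolecular allylboration at high dilution (2-alkoxycarbonyl allylboronate chemistry, closed chair transition state with the same sense of induction), followed by aqueous work-up of the borate, returns to the route at 23.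

Step 15. SN2 displacement at a ring carbinol flanked by the lactone may be slow, so that elimination towards C9 or simple recovery of the alcohol may prevail. The fallback inverts C8 by a redox pair. From 23, buffered Dess–Martin oxidation gives the C8 ketone F4. Luche reduction (NaBH4, CeCl3, MeOH, −78 °C) should deliver hydride to the carbonyl face next to H7, away from the lactone, and give the 8R alcohol F5. Acylation with methacrylic anhydride, Et3N and DMAP returns to the route at 25.

Step 4. E2 elimination of the β-oxygenated iodide, slow SN2 with an unactivated halide and proton exchange leading to a second alkylation may erode conversion and facial selectivity. The fallback uses a reactive propargylic electrophile and builds the aldehyde afterwards. From 3, LDA then propargyl bromide should give the trans propargyl lactone F6. Ruthenium-catalysed anti-Markovnikov hydration of the terminal alkyne (CpRu(MeCN)3PF6, 5,5′-bis(trifluoromethyl)-2,2′-bipyridine, aqueous NMP) converts it into aldehyde 7, where it rejoins the route.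

Further compounds
F1 | step 14 | (5R)-5-[(2S,5E)-2,6-bis({[tert-butyl(dimethyl)silyl]oxy}methyl)-8-[(4-methoxyphenyl)methoxy]oct-5-en-1-yl]-3-[(4,4,5,5-tetramethyl-1,3,2-dioxaborolan-2-yl)methyl]furan-2(5H)-one | COc1ccc(COCC/C(CO[Si](C)(C)C(C)(C)C)=C\CC[C@H](CO[Si](C)(C)C(C)(C)C)C[C@H]2OC(=O)C(CB3OC(C)(C)C(C)(C)O3)=C2)cc1
F2 | step 14 | (5R)-5-[(2S,5E)-2,6-bis({[tert-butyl(dimethyl)silyl]oxy}methyl)-8-hydroxyoct-5-en-1-yl]-3-[(4,4,5,5-tetramethyl-1,3,2-dioxaborolan-2-yl)methyl]furan-2(5H)-one | OCC/C(CO[Si](C)(C)C(C)(C)C)=C\CC[C@H](CO[Si](C)(C)C(C)(C)C)C[C@H]1OC(=O)C(CB2OC(C)(C)C(C)(C)O2)=C1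
F3 | step 14 | (3E,7S)-3,7-bis({[tert-butyl(dimethyl)silyl]oxy}methyl)-8-{(2R)-5-oxo-4-[(4,4,5,5-tetramethyl-1,3,2-dioxaborolan-2-yl)methyl]-2,5-dihydrofuran-2-yl}oct-3-enal | O=CC/C(CO[Si](C)(C)C(C)(C)C)=C\CC[C@H](CO[Si](C)(C)C(C)(C)C)C[C@H]1OC(=O)C(CB2OC(C)(C)C(C)(C)O2)=C1
F4 | step 15 | (3aS,6E,10S,11aR)-6,10-bis({[tert-butyl(dimethyl)silyl]oxy}methyl)-3-methylidene-3a,5,8,9,10,11-hexahydrocyclodeca[b]furan-2,4(3H,11aH)-dione (C8 ketone of 23) | O=C1C/C(CO[Si](C)(C)C(C)(C)C)=C\CC[C@H](CO[Si](C)(C)C(C)(C)C)C[C@H]2OC(=O)C(=C)[C@H]12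
F5 | step 15 | (3aR,4R,6E,10S,11aR)-6,10-bis({[tert-butyl(dimethyl)silyl]oxy}methyl)-4-hydroxy-3-methylidene-3a,4,5,8,9,10,11,11a-octahydrocyclodeca[b]furan-2(3H)-one (C8 epimer of 23) | O[C@@H]1C/C(CO[Si](C)(C)C(C)(C)C)=C\CC[C@H](CO[Si](C)(C)C(C)(C)C)C[C@H]2OC(=O)C(=C)[C@H]12
F6 | step 4 | (3S,5R)-5-ethenyl-3-(prop-2-yn-1-yl)oxolan-2-one | C#CC[C@@H]1C(=O)O[C@@H](C=C)C1
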